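(The numbers in the tables were computed with made-up constants; the scatter is artificial.)

To whoever takes over the bench: the flask is listed below with the two runs made before it, and this note says what it will hold when you come.

in all of them: starting material 0.020 M

| flask | reagent | capture agent | protic impurity | remark | time |
|---|---|---|---|---|---|
| summer | 0.47 equiv | 1 mM | 2 mM | run made earlier |  |
| winter | 1.9 equiv | 1 mM | 2 mM | run made earlier |  |
| flask | 0.950 equiv | 1.00 mM | 2.00 mM |  | 50 min |

- summer (time / min: isomer of the product / %, target / %): 2.50: 23.6, 6.2; 4.00: 24.3, 5.0; 6.00: 25.1, 5.5; 10.0: 25.8, 5.8; 20.0: 25.4, 5.3; 30.0: 25.3, 6.0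
- winter (time / min: isomer of the product / %, target / %): 2.00: 46.5, 13.0; 6.00: 51.9, 11.0; 10.0: 52.1, 11.3; 15.0: 52.5, 10.6; 25.0: 52.5, 10.9; 30.0: 52.0, 10.4

(standard deviation of a reading: 0.5 percentage points)

1. ratio of isomer of the product to target at 2.5 s
2. ratio of isomer of the product to target at 50 min

Start from the balance. I assume the protic impurity eats starting material one for one, so 90.0% of the charge can meet the reagent. The flask's 0.950 equiv is more than that, so starting material is the limiting reagent there, with reagent to spare to the amount of 5.00% of the starting material charged: don't add more. I also assume each molecule of capture agent takes one molecule out of what has reacted, which leaves a working pool of 85.0% in the flask.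

The winter run has the same limit and a pool of 85.0%. In the summer run the reagent limits, and the pool is 42.0%. The late readings give isomer of 25.5% in summer and 52.3% in winter, which is 0.607 and 0.615 of the pool. So carry the pool return, the isomer found per unit of working pool: 0.612. For target the return is 0.130.

In the flask at 50 min I therefore expect isomer at 52.0%, target at 11.1% and a ratio of 4.71. For the flask at 2.5 s I give no number: the earliest reading of the winter run, at 2.00 min, shows a ratio of 3.58, lower than the end ratio I expect, and that is as far back as the readings go.

The forecast gives 0.6 and 4.7, the first by its own account “a very uncertain extrapolation”. The flask gives 0.0622 and 4.69.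

    starting material + protic impurity → quenched substrate (k = 40.0 M⁻¹ s⁻¹)
    open intermediate + capture agent → trapped intermediate (k = 53.0 M⁻¹ s⁻¹)
    open intermediate ⇌ isomer of the product (K = 2.30, k = 0.0170 s⁻¹)
    starting material + reagent → open intermediate + by-product (k = 8.60 M⁻¹ s⁻¹)
    open intermediate ⇌ target (K = 0.490, k = 0.860 s⁻¹)

The flask holds isomer at 51.6% and target at 11.0% at 50.0 min, with 5.3% of the reagent's charge left and open intermediate at 22.4%. The half-life of isomer for going back through open intermediate is 1.6 min, short against 50 min, and the flask's isomer still stands at 51.6% at 500 min. With reagent at 0.380 equiv, the neighbour flask has a pool of 33.0%, so the pool return gives isomer at 20.2% and target at 4.29%. That neighbour flask stands at 20.0% isomer and 4.27% target.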